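**Plan**

1. Late cuts: the epoxide oxygen at C1/C2, the C1=C2 unsaturation, the C4 and C5 oxygens, both ester C–O bonds, the O8–C12 lactone bond, and then C4–C15, which leaves a C4≡C5 alkyne.
2. Enabling feature: in the ten-membered carbocycle C1–C10, C6 is a carbinol and its neighbour C7 carries C11(=C13)C12. This homoallylic alcohol is the product pattern of a [2,3]-Wittig shift, so cutting C6–C7 and joining O6 to C13 gives a thirteen-membered propargylic allylic ether in which C6–H is the most acidic position.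
3. Early cuts: O–C13 (Williamson), C3–C4 (acetylide addition) and C7–C8 (alkenyllithium addition). Building blocks are (S)-citronellal (C8–C10, C1–C3, C14) and prop-2-yn-1-ol, used twice (C7/C11/C12/C13 and C4–C6).
4. Forward order: chain, thirteen-membered ether ring, ten-membered carbocycle by ring contraction, C15, crotonate, lactone ring, diol and acetate, enone, epoxide ring.
5. Stereochemistry: C10 from (S)-citronellal; C8 by CBS reduction; C6 and C7 in the ring contraction, steered by C8 and the (Z)-C7=C11 geometry; C4 and C5 by syn-dihydroxylation of the (E)-alkene on its outer face; C1 and C2 by epoxidation of the (Z)-enone on its exposed face.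

Key step: step 16

Remark: ring carbons carry germacranolide numbers throughout (C1–C10 ring, C11–C13 lactone carbons, C14 on C10, C15 on C4); the C6 carbanion is made by deprotonation next to a C4≡C5 alkyne, and the C15 methyl is added to that alkyne after the ring contraction.

**Route**

Step 1
Reactants: 1 prop-2-yn-1-ol
Product: 3 (Z)-3-iodo-2-methylprop-2-en-1-ol, via alkenylmagnesium chelate 2 (not isolated)
Conditions: MeMgBr (2.5 equiv), CuI (10 mol %), THF, −10 °C → rt; then I2, −78 → 0 °C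
Reagents that add atoms: methylmagnesium bromide (C[Mg]Br); iodine (II)
Why: Copper-catalysed anti-carbomagnesiation of the propargylic alkoxide puts methyl on the internal carbon (C11) and magnesium on the terminal carbon (C7) cis to the CH2O arm in a five-membered chelate, and iodinolysis with retention gives the (Z)-iodoalkene that later fixes the C7=C11 geometry.

Step 2
Reactants: 3 (Z)-3-iodo-2-methylprop-2-en-1-ol
Product: 4 (Z)-1-iodo-3-[(4-methoxybenzyl)oxy]-2-methylprop-1-ene
Conditions: NaH, 4-methoxybenzyl chloride, Bu4NI (cat.), THF/DMF, 0 °C → rt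
Reagents that add atoms: 4-methoxybenzyl chloride (COc1ccc(CCl)cc1)
Why: Williamson etherification; a benzyl-type ether is chosen because a silyl ether cis to the later carbon–lithium bond could migrate from oxygen to carbon.

Step 3
Reactants: 4 (Z)-iodoalkene PMB ether; 5 (S)-citronellal
Product: 7 (2Z,6S)-1-[(4-methoxybenzyl)oxy]-2,6,10-trimethylundeca-2,9-dien-4-ol as both C4 epimers, via alkenyllithium 6 (not isolated)
Conditions: t-BuLi (2.1 equiv), Et2O, −78 °C; then 5, −78 °C; then H2O
Reagents that add atoms: none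
Why: Iodine–lithium exchange occurs with retention of alkene geometry and the alkenyllithium adds 1,2 to the aldehyde (C7–C8 bond); C8 forms without control and is corrected in steps 4 and 5.

Step 4
Reactants: 7 allylic alcohol (C8 epimers)
Product: 8 (2Z,6S)-1-[(4-methoxybenzyl)oxy]-2,6,10-trimethylundeca-2,9-dien-4-one
Conditions: Dess–Martin periodinane, CH2Cl2, 0 °C → rt
Reagents that add atoms: none
Why: Dess–Martin oxidation of the allylic alcohol under neutral conditions gives the enone without (Z)/(E) isomerisation.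

Step 5
Reactants: 8 (Z)-enone
Product: 9 (2Z,4R,6S)-1-[(4-methoxybenzyl)oxy]-2,6,10-trimethylundeca-2,9-dien-4-ol
Conditions: (S)-2-methyl-CBS-oxazaborolidine (20 mol %), catecholborane, toluene, −78 °C; then aqueous work-up
Reagents that add atoms: none
Why: Corey–Bakshi–Shibata reduction: with the alkenyl group as the large and the CH2 chain as the small substituent, the (S)-catalyst delivers hydride to the face that gives the (R)-carbinol at C8, and catecholborane at low temperature avoids hydroboration of the two alkenes.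

Step 6
Reactants: 9 (R)-allylic alcohol
Product: 10 tert-butyl{[(2Z,4R,6S)-1-[(4-methoxybenzyl)oxy]-2,6,10-trimethylundeca-2,9-dien-4-yl]oxy}dimethylsilane
Conditions: TBSCl, imidazole, DMF, rt
Reagents that add atoms: tert-butyldimethylsilyl chloride (CC(C)(C)[Si](C)(C)Cl)
Why: Standard silylation of a secondary allylic alcohol; the TBS ether should be stable to every reagent up to step 21.

Step 7
Reactants: 10 diene TBS ether
Product: 12 (4S,6R,7Z)-6-[(tert-butyldimethylsilyl)oxy]-9-[(4-methoxybenzyl)oxy]-4,8-dimethylnon-7-enal, via 9,10-diol 11 (not isolated)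
Conditions: K2OsO2(OH)4 (1 mol %), N-methylmorpholine N-oxide (1.1 equiv), acetone/H2O, 0 °C; then NaIO4, THF/H2O, rt
Reagents that add atoms: N-methylmorpholine N-oxide (C[N+]1([O-])CCOCC1) and water (O), which supply the oxygens of 11, one of which remains as the aldehyde oxygen of 12
Why: Upjohn dihydroxylation followed by periodate glycol cleavage (a two-stage Lemieux–Johnson sequence): the electron-rich, unhindered isopropylidene alkene is osmylated in preference to the (Z)-alkene flanked by two allylic C–O bonds, and cleavage unveils C3 as an aldehyde.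

Step 8
Reactants: 1 prop-2-yn-1-ol
Product: 13 triethyl(prop-2-yn-1-yloxy)silane
Conditions: Et3SiCl, imidazole, CH2Cl2, 0 °C
Reagents that add atoms: chlorotriethylsilane (CC[Si](Cl)(CC)CC)
Why: Standard silylation; the triethylsilyl ether is chosen so that it can later be removed in the presence of the secondary TBS ether.

Step 9
Reactants: 12 aldehyde; 13 triethyl(prop-2-yn-1-yloxy)silane
Product: 15 (2Z,4R,6S)-4-[(tert-butyldimethylsilyl)oxy]-1-[(4-methoxybenzyl)oxy]-2,6-dimethyl-12-[(triethylsilyl)oxy]dodec-2-en-10-yn-9-ol as both C9 epimers, via lithium acetylide 14 (not isolated)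
Conditions: 13, n-BuLi, THF, −78 °C; then 12, −78 → −40 °C; then H2O
Reagents that add atoms: none
Why: Addition of a lithium acetylide to an aldehyde forms the C3–C4 bond; the carbinol configuration is irrelevant because C3 is oxidised in the next step.

Step 10
Reactants: 15 propargylic alcohol
Product: 16 (2Z,4R,6S)-4-[(tert-butyldimethylsilyl)oxy]-1-[(4-methoxybenzyl)oxy]-2,6-dimethyl-12-[(triethylsilyl)oxy]dodec-2-en-10-yn-9-one
Conditions: Dess–Martin periodinane, pyridine, CH2Cl2, 0 °C
Reagents that add atoms: none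
Why: Dess–Martin oxidation of a propargylic alcohol to the ynone; pyridine buffers the acetic acid so that the silyl ethers survive.

Step 11
Reactants: 16 ynone
Product: 17 (2Z,4R,6S)-4-[(tert-butyldimethylsilyl)oxy]-9,9-(ethylenedioxy)-1-[(4-methoxybenzyl)oxy]-2,6-dimethyl-12-[(triethylsilyl)oxy]dodec-2-en-10-yne
Conditions: 1,2-bis(trimethylsilyloxy)ethane, Me3SiOTf (5 mol %), CH2Cl2, −78 → −20 °C; pyridine quench
Reagents that add atoms: 1,2-bis(trimethylsilyloxy)ethane (C[Si](C)(C)OCCO[Si](C)(C)C)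
Why: Ketalisation with the bis-silyl ether of ethylene glycol under silyl triflate catalysis (Noyori conditions) is aprotic and cold, so the ynone is masked without conjugate addition or loss of the silyl and PMB groups before the organolithium and hydride steps.

Step 12
Reactants: 17 ketal PMB ether
Product: 18 (2Z,4R,6S)-4-[(tert-butyldimethylsilyl)oxy]-9,9-(ethylenedioxy)-2,6-dimethyl-12-[(triethylsilyl)oxy]dodec-2-en-10-yn-1-ol
Conditions: DDQ, CH2Cl2/pH 7 buffer, 0 °C
Reagents that add atoms: none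
Why: Oxidative cleavage of the 4-methoxybenzyl ether by DDQ (hydride abstraction from the electron-rich benzylic position, then hydrolysis) leaves silyl ethers, ketal and alkyne untouched.

Step 13
Reactants: 18 (Z)-allylic alcohol
Product: 20 (2Z,4R,6S)-4-[(tert-butyldimethylsilyl)oxy]-1-chloro-9,9-(ethylenedioxy)-2,6-dimethyl-12-[(triethylsilyl)oxy]dodec-2-en-10-yne, via allylic mesylate 19 (not isolated)
Conditions: MsCl, 2,4,6-collidine, LiCl, DMF, 0 °C
Reagents that add atoms: lithium chloride ([Li+].[Cl-]); methanesulfonyl chloride (CS(=O)(=O)Cl) adds atoms only to 19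
Why: Mesylation and in situ SN2 displacement by chloride convert the primary allylic alcohol into the chloride without allylic transposition, so the (Z)-geometry is kept.

Step 14
Reactants: 20 allylic chloride
Product: 21 (7S,9R,10Z)-9-[(tert-butyldimethylsilyl)oxy]-12-chloro-4,4-(ethylenedioxy)-7,11-dimethyldodec-10-en-2-yn-1-ol
Conditions: pyridinium p-toluenesulfonate (cat.), MeOH/CH2Cl2, 0 °C
Reagents that add atoms: none
Why: Acid-catalysed methanolysis removes the primary triethylsilyl ether far faster than the hindered secondary TBS ether, and the ketal, flanked by the electron-withdrawing alkyne, is stable at this acidity.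

Step 15
Reactants: 21 chloro propargylic alcohol
Product: 22 tert-butyl{[(11Z,13R,15S)-11,15-dimethyl-1,4,9-trioxaspiro[4.12]heptadec-11-en-6-yn-13-yl]oxy}dimethylsilane (thirteen-membered ether: O between C6 and C13; C4≡C5; (Z)-C7=C11; C3 dioxolane; 8R; 10S)
Conditions: NaH, Bu4NI (cat.), THF, 65 °C, slow addition of 21 (final about 0.003 M)
Reagents that add atoms: none
Why: Intramolecular Williamson etherification (SN2 of the propargylic alkoxide on the primary allylic chloride) under high dilution closes the thirteen-membered ring; the alkyne and the (Z)-alkene remove rotors from the chain, and macrocyclic propargylic allylic ethers of this size are known to form in this way.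

Step 16
Reactants: 22 thirteen-membered propargylic allylic ether
Product: 24 (6S,7R,8R,10S)-8-[(tert-butyldimethylsilyl)oxy]-3,3-(ethylenedioxy)-10-methyl-7-(prop-1-en-2-yl)cyclodec-4-yn-6-ol, via C6-lithiated ether 23 (not isolated)
Conditions: n-BuLi (1.5 equiv), THF, −78 °C; then H2O at −78 °C
Reagents that add atoms: none
Why: n-BuLi removes a proton from C6, the only position that is both propargylic and next to the ether oxygen, and the carbanion attacks C7 through a five-membered envelope transition state (C6, O, C13, C11, C7) while O–C13 breaks and C11=C13 becomes the isopropenyl alkene; this is a [2,3]-Wittig rearrangement. The closest known reaction type is the contraction of thirteen-membered propargylic allylic ethers to cyclodec-4-yn-6-ols bearing a 7-isopropenyl group. The ten-membered carbocycle is closed by transannular C6–C7 bond formation, that is by ring contraction in which O, C13 and C11 leave the ring. C7 is set relative to C8 because H8 eclipses the (Z)-alkene (A(1,3) strain with C13), which puts the ring arm C9 on the attacked face and the silyloxy group on the other; C6 is set relative to C7 because the alkynyl arm and C8 are tied together by the ring and must lie on the same side of the envelope, which with the (Z)-alkene gives the hydroxyl and the isopropenyl group cis. The step needs the [2,3] path to win over the [1,2] shift and over loss of a ketal oxygen from the propargyl anion, which the low temperature and the concerted cyclic pathway should secure, and it needs deprotonation at C6 and not at C13, which the higher acidity of the propargylic position secures.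

Step 17
Reactants: 24 cyclodecynol
Product: 26 (4Z,6S,7R,8R,10S)-8-[(tert-butyldimethylsilyl)oxy]-3,3-(ethylenedioxy)-4-iodo-10-methyl-7-(prop-1-en-2-yl)cyclodec-4-en-6-ol, via alkenylalanate 25 (not isolated)
Conditions: NaAlH2(OCH2CH2OCH3)2, THF, 0 °C → rt; EtOAc; then I2, THF, −78 → 0 °C
Reagents that add atoms: iodine (II)
Why: Hydroxyl-directed trans-hydroalumination of the propargylic alcohol: the alkoxyaluminate delivers hydride to C5 and aluminium to C4 in a five-membered ring, and iodinolysis with retention gives the (Z)-iodoalkene, in which C3 and C6 are already trans as required for the (E)-C4=C5 alkene.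

Step 18
Reactants: 26 alkenyl iodide
Product: 27 (4E,6R,7R,8R,10S)-8-[(tert-butyldimethylsilyl)oxy]-3,3-(ethylenedioxy)-4,10-dimethyl-7-(prop-1-en-2-yl)cyclodec-4-en-6-ol
Conditions: Me2CuLi (preformed, excess), Et2O, 0 °C; then H2O
Reagents that add atoms: lithium dimethylcuprate ([Li+].C[Cu-]C)
Why: Cuprate cross-coupling of the alkenyl iodide (Corey–House type) replaces iodine by methyl with retention and so installs C15 on an (E)-trisubstituted alkene.

Step 19
Reactants: 27 allylic alcohol
Product: 28 (4E,6R,7R,8R,10S)-8-[(tert-butyldimethylsilyl)oxy]-3,3-(ethylenedioxy)-4,10-dimethyl-7-(prop-1-en-2-yl)cyclodec-4-en-6-yl (E)-but-2-enoate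
Conditions: (E)-but-2-enoic anhydride, DMAP (cat.), pyridine, CH2Cl2, rt
Reagents that add atoms: (E)-but-2-enoic anhydride (C/C=C/C(=O)OC(=O)/C=C/C)
Why: DMAP-catalysed acylation of the secondary allylic alcohol; C6 is esterified before C12 is oxidised so that the later lactone can close only onto O8.

Step 20
Reactants: 28 crotonate
Product: 29 (4E,6R,7R,8R,10S)-8-[(tert-butyldimethylsilyl)oxy]-3,3-(ethylenedioxy)-7-(3-hydroxyprop-1-en-2-yl)-4,10-dimethylcyclodec-4-en-6-yl (E)-but-2-enoate
Conditions: SeO2 (0.5 equiv), t-BuOOH (anhydrous), CH2Cl2, rt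
Reagents that add atoms: tert-butyl hydroperoxide (CC(C)(C)OO), oxygen passed on through SeO2 (O=[Se]=O)
Why: Catalytic Riley oxidation (ene reaction of the selenium reagent followed by [2,3]-shift) hydroxylates the methyl group of the 1,1-disubstituted alkene; the ring alkene is deactivated by the allylic ester and ketal and its only allylic methyl sits cis to C6, the disfavoured site.

Step 21
Reactants: 29 allylic alcohol TBS ether
Product: 30 (4E,6R,7S,8R,10S)-3,3-(ethylenedioxy)-8-hydroxy-7-(3-hydroxyprop-1-en-2-yl)-4,10-dimethylcyclodec-4-en-6-yl (E)-but-2-enoate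
Conditions: HF·pyridine, pyridine, THF, 0 °C → rt
Reagents that add atoms: none
Why: Fluoride-mediated cleavage of the TBS ether with buffered HF·pyridine; the weakly acidic medium spares the ketal and does not promote acyl migration from O6.

Step 22
Reactants: 30 diol
Product: 33 (4E,6R,7S,8R,10S)-6-[(E)-but-2-enoyloxy]-3,3-(ethylenedioxy)germacra-4,11(13)-dien-12,8-olide, via hydroxy enal 31 (not isolated), via lactol 32 (not isolated)
Conditions: MnO2 (activated, excess), CH2Cl2, rt
Reagents that add atoms: none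
Why: MnO2 oxidises the primary allylic alcohol to the enal, the C8 hydroxyl adds to give the five-membered lactol, and further oxidation of this activated hemiacetal gives the α-methylene-γ-lactone (oxidative lactonisation of a 2-methylene-1,4-diol) with C7 and C8 unchanged.

Step 23
Reactants: 33 lactone
Product: 34 (4S,5R,6S,7S,8R,10S)-6-[(E)-but-2-enoyloxy]-3,3-(ethylenedioxy)-4,5-dihydroxygermacr-11(13)-en-12,8-olide
Conditions: OsO4 (5 mol %), N-methylmorpholine N-oxide, acetone/H2O, 0 °C → rt
Reagents that add atoms: N-methylmorpholine N-oxide (C[N+]1([O-])CCOCC1) and water (O)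
Why: Upjohn syn-dihydroxylation: OsO4 adds to the outer face of the strained (E)-ring alkene, the face being fixed by the conformer in which H6 eclipses the alkene next to C15 (A(1,3) strain) and C7 lies under the ring, which gives 4S and 5R, while the conjugated exocyclic methylene and the crotonate are poorer donors and should react more slowly.

Step 24
Reactants: 34 diol
Product: 35 (4S,5R,6S,7S,8R,10S)-5-acetoxy-6-[(E)-but-2-enoyloxy]-3,3-(ethylenedioxy)-4-hydroxygermacr-11(13)-en-12,8-olide
Conditions: Ac2O, DMAP (cat.), pyridine, CH2Cl2, 0 °C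
Reagents that add atoms: acetic anhydride (CC(=O)OC(C)=O)
Why: Acetylation distinguishes the secondary C5 hydroxyl from the tertiary C4 hydroxyl on steric grounds.

Step 25
Reactants: 35 acetate ketal
Product: 36 (4S,5R,6S,7S,8R,10S)-5-acetoxy-6-[(E)-but-2-enoyloxy]-4-hydroxy-3-oxogermacr-11(13)-en-12,8-olide
Conditions: TsOH·H2O (cat.), acetone/H2O, 40 °C
Reagents that add atoms: water (O)
Why: Acid-catalysed transketalisation to acetone and hydrolysis liberate the C3 ketone; esters and lactone are stable to dilute acid, and C4 carries no hydrogen and cannot epimerise.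

Step 26
Reactants: 36 ketone
Product: 39 (1Z,4S,5R,6S,7S,8R,10R)-5-acetoxy-6-[(E)-but-2-enoyloxy]-4-hydroxy-3-oxogermacra-1,11(13)-dien-12,8-olide, via silyl enol ether 37 (not isolated), via silylated enone 38 (not isolated)
Conditions: Me3SiOTf (2.5 equiv), Et3N, CH2Cl2, 0 °C; then Pd(OAc)2 (1.1 equiv), MeCN, rt; then citric acid, MeOH
Reagents that add atoms: none
Why: Saegusa–Ito oxidation: soft enolisation can only occur towards C2, the palladium enolate undergoes β-hydride elimination from C1, and in the ten-membered ring the conjugated enone is expected as the (Z)-isomer; the tertiary silyl ether formed in passing is removed in the acidic work-up.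

Step 27
Reactants: 39 (Z)-enone
Product: 40 (1S,2S,4S,5R,6S,7S,8R,10R)-5-acetoxy-6-[(E)-but-2-enoyloxy]-1,2-epoxy-4-hydroxy-3-oxogermacr-11(13)-en-12,8-olide (CNP0358125.1)
Conditions: t-BuOOH, DBU (cat.), CH2Cl2, 0 °C
Reagents that add atoms: tert-butyl hydroperoxide (CC(C)(C)OO)
Why: Weitz–Scheffer epoxidation: the hydroperoxide anion adds to C1 of the enone, a better acceptor than the two enoates, from the face turned outward when H10 eclipses the C1=C2 bond, and closure of the peroxy enolate within the ring gives the cis-epoxide with 1S and 2S.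

**Compound list**

1 | prop-2-yn-1-ol | C#CCO | starting material
2 | 4-methyl-2,5-dihydro-1,2-oxamagnesole (alkenylmagnesium chelate) | CC1=C[Mg]OC1 | intermediate (not isolated)
3 | (Z)-3-iodo-2-methylprop-2-en-1-ol | OC/C(C)=C\I | intermediate
4 | (Z)-1-iodo-3-[(4-methoxybenzyl)oxy]-2-methylprop-1-ene | COc1ccc(COC/C(C)=C\I)cc1 | intermediate
5 | (S)-citronellal | O=CC[C@@H](C)CCC=C(C)C | starting material
6 | (Z)-3-[(4-methoxybenzyl)oxy]-2-methylprop-1-enyllithium | COc1ccc(COC/C(C)=C\[Li])cc1 | intermediate (not isolated)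
7 | (2Z,6S)-1-[(4-methoxybenzyl)oxy]-2,6,10-trimethylundeca-2,9-dien-4-ol, C4 epimers | COc1ccc(COC/C(C)=C\C(O)C[C@@H](C)CCC=C(C)C)cc1 | intermediate
8 | (2Z,6S)-1-[(4-methoxybenzyl)oxy]-2,6,10-trimethylundeca-2,9-dien-4-one | COc1ccc(COC/C(C)=C\C(=O)C[C@@H](C)CCC=C(C)C)cc1 | intermediate
9 | (2Z,4R,6S)-1-[(4-methoxybenzyl)oxy]-2,6,10-trimethylundeca-2,9-dien-4-ol | COc1ccc(COC/C(C)=C\[C@H](O)C[C@@H](C)CCC=C(C)C)cc1 | intermediate
10 | TBS ether of 9 | COc1ccc(COC/C(C)=C\[C@H](O[Si](C)(C)C(C)(C)C)C[C@@H](C)CCC=C(C)C)cc1 | intermediate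
11 | (2Z,4R,6S)-4-[(tert-butyldimethylsilyl)oxy]-1-[(4-methoxybenzyl)oxy]-2,6,10-trimethylundec-2-ene-9,10-diol, C9 epimers | COc1ccc(COC/C(C)=C\[C@H](O[Si](C)(C)C(C)(C)C)C[C@@H](C)CCC(O)C(C)(C)O)cc1 | intermediate (not isolated)
12 | (4S,6R,7Z)-6-[(tert-butyldimethylsilyl)oxy]-9-[(4-methoxybenzyl)oxy]-4,8-dimethylnon-7-enal | COc1ccc(COC/C(C)=C\[C@H](O[Si](C)(C)C(C)(C)C)C[C@@H](C)CCC=O)cc1 | intermediate
13 | triethyl(prop-2-yn-1-yloxy)silane | C#CCO[Si](CC)(CC)CC | intermediate
14 | [3-(triethylsilyloxy)prop-1-yn-1-yl]lithium | [Li]C#CCO[Si](CC)(CC)CC | intermediate (not isolated)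
15 | (2Z,4R,6S)-4-[(tert-butyldimethylsilyl)oxy]-1-[(4-methoxybenzyl)oxy]-2,6-dimethyl-12-[(triethylsilyl)oxy]dodec-2-en-10-yn-9-ol, C9 epimers | COc1ccc(COC/C(C)=C\[C@H](O[Si](C)(C)C(C)(C)C)C[C@@H](C)CCC(O)C#CCO[Si](CC)(CC)CC)cc1 | intermediate
16 | corresponding dodec-2-en-10-yn-9-one | COc1ccc(COC/C(C)=C\[C@H](O[Si](C)(C)C(C)(C)C)C[C@@H](C)CCC(=O)C#CCO[Si](CC)(CC)CC)cc1 | intermediate
17 | 9,9-ethylenedioxy ketal of 16 | COc1ccc(COC/C(C)=C\[C@H](O[Si](C)(C)C(C)(C)C)C[C@@H](C)CCC2(OCCO2)C#CCO[Si](CC)(CC)CC)cc1 | intermediate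
18 | (2Z,4R,6S)-4-[(tert-butyldimethylsilyl)oxy]-9,9-(ethylenedioxy)-2,6-dimethyl-12-[(triethylsilyl)oxy]dodec-2-en-10-yn-1-ol | OC/C(C)=C\[C@H](O[Si](C)(C)C(C)(C)C)C[C@@H](C)CCC1(OCCO1)C#CCO[Si](CC)(CC)CC | intermediate
19 | methanesulfonate of 18 | CS(=O)(=O)OC/C(C)=C\[C@H](O[Si](C)(C)C(C)(C)C)C[C@@H](C)CCC1(OCCO1)C#CCO[Si](CC)(CC)CC | intermediate (not isolated)
20 | (2Z,4R,6S)-1-chloro analogue of 18 | ClC/C(C)=C\[C@H](O[Si](C)(C)C(C)(C)C)C[C@@H](C)CCC1(OCCO1)C#CCO[Si](CC)(CC)CC | intermediate
21 | (7S,9R,10Z)-9-[(tert-butyldimethylsilyl)oxy]-12-chloro-4,4-(ethylenedioxy)-7,11-dimethyldodec-10-en-2-yn-1-ol | ClC/C(C)=C\[C@H](O[Si](C)(C)C(C)(C)C)C[C@@H](C)CCC1(OCCO1)C#CCO | intermediate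
22 | tert-butyl{[(11Z,13R,15S)-11,15-dimethyl-1,4,9-trioxaspiro[4.12]heptadec-11-en-6-yn-13-yl]oxy}dimethylsilane (thirteen-membered ether) | C1[C@H](C)C[C@@H](O[Si](C)(C)C(C)(C)C)/C=C(C)\COCC#CC2(OCCO2)C1 | intermediate
23 | C6-lithiated derivative of 22 | C1[C@H](C)C[C@@H](O[Si](C)(C)C(C)(C)C)/C=C(C)\COC([Li])C#CC2(OCCO2)C1 | intermediate (not isolated)
24 | (6S,7R,8R,10S)-8-[(tert-butyldimethylsilyl)oxy]-3,3-(ethylenedioxy)-10-methyl-7-(prop-1-en-2-yl)cyclodec-4-yn-6-ol | O[C@@H]1C#CC2(OCCO2)CC[C@H](C)C[C@@H](O[Si](C)(C)C(C)(C)C)[C@@H]1C(C)=C | intermediate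
25 | sodium alkenylalanate from 24 (Al bound to O6 and C4) | COCCO[Al-]3(OCCOC)O[C@@H]1/C=C3/C2(OCCO2)CC[C@H](C)C[C@@H](O[Si](C)(C)C(C)(C)C)[C@@H]1C(C)=C.[Na+] | intermediate (not isolated)
26 | (4Z,6S,7R,8R,10S)-8-[(tert-butyldimethylsilyl)oxy]-3,3-(ethylenedioxy)-4-iodo-10-methyl-7-(prop-1-en-2-yl)cyclodec-4-en-6-ol | O[C@@H]1/C=C(I)/C2(OCCO2)CC[C@H](C)C[C@@H](O[Si](C)(C)C(C)(C)C)[C@@H]1C(C)=C | intermediate
27 | (4E,6R,7R,8R,10S)-8-[(tert-butyldimethylsilyl)oxy]-3,3-(ethylenedioxy)-4,10-dimethyl-7-(prop-1-en-2-yl)cyclodec-4-en-6-ol | O[C@@H]1/C=C(C)/C2(OCCO2)CC[C@H](C)C[C@@H](O[Si](C)(C)C(C)(C)C)[C@@H]1C(C)=C | intermediate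
28 | 6-O-[(E)-but-2-enoate] of 27 | C/C=C/C(=O)O[C@@H]1/C=C(C)/C2(OCCO2)CC[C@H](C)C[C@@H](O[Si](C)(C)C(C)(C)C)[C@@H]1C(C)=C | intermediate
29 | 7-(3-hydroxyprop-1-en-2-yl) analogue of 28 | C/C=C/C(=O)O[C@@H]1/C=C(C)/C2(OCCO2)CC[C@H](C)C[C@@H](O[Si](C)(C)C(C)(C)C)[C@@H]1C(=C)CO | intermediate
30 | (4E,6R,7S,8R,10S)-3,3-(ethylenedioxy)-8-hydroxy-7-(3-hydroxyprop-1-en-2-yl)-4,10-dimethylcyclodec-4-en-6-yl (E)-but-2-enoate | C/C=C/C(=O)O[C@@H]1/C=C(C)/C2(OCCO2)CC[C@H](C)C[C@@H](O)[C@@H]1C(=C)CO | intermediate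
31 | 8-hydroxy 12-enal from 30 | C/C=C/C(=O)O[C@@H]1/C=C(C)/C2(OCCO2)CC[C@H](C)C[C@@H](O)[C@@H]1C(=C)C=O | intermediate (not isolated)
32 | 12,8-lactol, C12 epimers | C=C1C(O)O[C@@H]2C[C@@H](C)CCC3(OCCO3)/C(C)=C/[C@@H](OC(=O)/C=C/C)[C@@H]12 | intermediate (not isolated)
33 | (4E,6R,7S,8R,10S)-6-[(E)-but-2-enoyloxy]-3,3-(ethylenedioxy)germacra-4,11(13)-dien-12,8-olide | C=C1C(=O)O[C@@H]2C[C@@H](C)CCC3(OCCO3)/C(C)=C/[C@@H](OC(=O)/C=C/C)[C@@H]12 | intermediate
34 | (4S,5R,6S,7S,8R,10S)-6-[(E)-but-2-enoyloxy]-3,3-(ethylenedioxy)-4,5-dihydroxygermacr-11(13)-en-12,8-olide | C=C1C(=O)O[C@@H]2C[C@@H](C)CCC3(OCCO3)[C@@](C)(O)[C@H](O)[C@@H](OC(=O)/C=C/C)[C@@H]12 | intermediate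
35 | 5-O-acetate of 34 | C=C1C(=O)O[C@@H]2C[C@@H](C)CCC3(OCCO3)[C@@](C)(O)[C@H](OC(C)=O)[C@@H](OC(=O)/C=C/C)[C@@H]12 | intermediate
36 | (4S,5R,6S,7S,8R,10S)-5-acetoxy-6-[(E)-but-2-enoyloxy]-4-hydroxy-3-oxogermacr-11(13)-en-12,8-olide | C=C1C(=O)O[C@@H]2C[C@@H](C)CCC(=O)[C@@](C)(O)[C@H](OC(C)=O)[C@@H](OC(=O)/C=C/C)[C@@H]12 | intermediate
37 | 3-(trimethylsilyloxy)-2-ene with 4-O-trimethylsilyl ether, from 36 | C=C1C(=O)O[C@@H]2C[C@@H](C)CC=C(O[Si](C)(C)C)[C@@](C)(O[Si](C)(C)C)[C@H](OC(C)=O)[C@@H](OC(=O)/C=C/C)[C@@H]12 | intermediate (not isolated)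
38 | 4-O-trimethylsilyl ether of 39 | C=C1C(=O)O[C@@H]2C[C@@H](C)/C=C\C(=O)[C@@](C)(O[Si](C)(C)C)[C@H](OC(C)=O)[C@@H](OC(=O)/C=C/C)[C@@H]12 | intermediate (not isolated)
39 | (1Z,4S,5R,6S,7S,8R,10R)-5-acetoxy-6-[(E)-but-2-enoyloxy]-4-hydroxy-3-oxogermacra-1,11(13)-dien-12,8-olide | C=C1C(=O)O[C@@H]2C[C@@H](C)/C=C\C(=O)[C@@](C)(O)[C@H](OC(C)=O)[C@@H](OC(=O)/C=C/C)[C@@H]12 | intermediate
40 | (1S,2S,4S,5R,6S,7S,8R,10R)-5-acetoxy-6-[(E)-but-2-enoyloxy]-1,2-epoxy-4-hydroxy-3-oxogermacr-11(13)-en-12,8-olide (CNP0358125.1) | C=C1C(=O)O[C@@H]2C[C@@H](C)[C@@H]3O[C@@H]3C(=O)[C@@](C)(O)[C@H](OC(C)=O)[C@@H](OC(=O)/C=C/C)[C@@H]12 | target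

**Step count and risks**

Total: 27 steps. Longest linear sequence: 26 steps (from 1 through steps 1–7 and 9–27); 24 steps from (S)-citronellal 5.

Steps most likely to fail:

1. Step 23. Osmylation may occur at the conjugated exocyclic C11=C13 alkene or at the crotonate in competition with the hindered ring alkene. Fallback, setting out from 33 and returning at 35: conjugate addition of dimethylamine (THF, 0 °C) masks the methylene lactone as the amine adduct F1. The same OsO4/N-methylmorpholine N-oxide conditions then give the 4,5-diol F2, and acetylation (Ac2O, DMAP, pyridine) gives the 5-acetate F3. Methyl iodide converts F3 into the quaternary ammonium iodide F4, and aqueous NaHCO3 eliminates trimethylamine to restore the methylene lactone in 35.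

2. Step 26. β-Hydride elimination from the palladium enolate may give an (E)/(Z) mixture, or palladium may isomerise or consume the conjugated lactone. Fallback, setting out from the silyl enol ether 37 and returning at 38: PhSeCl (CH2Cl2, −78 °C) gives the 2-phenylselanyl ketone F5. Oxidation with H2O2/pyridine at 0 °C gives the selenoxide F6, whose syn-elimination delivers the silylated enone 38, which the acidic work-up of step 26 converts into 39.

3. Step 27. The peroxide anion may add to the α-methylene lactone, or may approach the enone from the inner face. Fallback, setting out from 39 and returning at 40: Luche reduction (NaBH4, CeCl3·7H2O, MeOH, −78 °C) gives the allylic alcohol F7. Hydroxyl-directed epoxidation with VO(acac)2/t-BuOOH leaves the electron-poor alkenes untouched, places the oxygen on the face of the C3 hydroxyl and gives the epoxy alcohol F8. Dess–Martin oxidation of F8 gives 40.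

Further compounds
F1 | step 23 | 13-(dimethylamino)-11,13-dihydro derivative of 33, C11 epimers | CN(C)CC1C(=O)O[C@@H]2C[C@@H](C)CCC3(OCCO3)/C(C)=C/[C@@H](OC(=O)/C=C/C)[C@@H]12
F2 | step 23 | 4,5-diol of F1 | CN(C)CC1C(=O)O[C@@H]2C[C@@H](C)CCC3(OCCO3)[C@@](C)(O)[C@H](O)[C@@H](OC(=O)/C=C/C)[C@@H]12
F3 | step 23 | 5-O-acetate of F2 | CN(C)CC1C(=O)O[C@@H]2C[C@@H](C)CCC3(OCCO3)[C@@](C)(O)[C@H](OC(C)=O)[C@@H](OC(=O)/C=C/C)[C@@H]12
F4 | step 23 | N-methyl quaternary ammonium iodide of F3 | C[N+](C)(C)CC1C(=O)O[C@@H]2C[C@@H](C)CCC3(OCCO3)[C@@](C)(O)[C@H](OC(C)=O)[C@@H](OC(=O)/C=C/C)[C@@H]12.[I-]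
F5 | step 26 | 2-(phenylselanyl) 3-ketone with 4-O-trimethylsilyl ether, C2 epimers | C=C1C(=O)O[C@@H]2C[C@@H](C)CC([Se]c3ccccc3)C(=O)[C@@](C)(O[Si](C)(C)C)[C@H](OC(C)=O)[C@@H](OC(=O)/C=C/C)[C@@H]12
F6 | step 26 | selenoxide of F5 | C=C1C(=O)O[C@@H]2C[C@@H](C)CC([Se](=O)c3ccccc3)C(=O)[C@@](C)(O[Si](C)(C)C)[C@H](OC(C)=O)[C@@H](OC(=O)/C=C/C)[C@@H]12
F7 | step 27 | (1Z)-3-hydroxy analogue of 39, C3 configuration set by hydride attack | C=C1C(=O)O[C@@H]2C[C@@H](C)/C=C\C(O)[C@@](C)(O)[C@H](OC(C)=O)[C@@H](OC(=O)/C=C/C)[C@@H]12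
F8 | step 27 | 1,2-epoxy-3-hydroxy analogue of 40 | C=C1C(=O)O[C@@H]2C[C@@H](C)[C@@H]3O[C@@H]3C(O)[C@@](C)(O)[C@H](OC(C)=O)[C@@H](OC(=O)/C=C/C)[C@@H]12
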